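**Assumptions (one line each)**
- The target has no stereocenters, so no enantiomer or diastereomer issue arises. The "single enantiomer" requirement is trivially met.
- The B ring is 2,5-dihydroxy-4-methoxyphenyl, read from the SMILES as 2′,5′-(OH)₂-4′-OMe with 3-, 5- and 7-OMe.
- Friedel–Crafts acylation of 3,5-dimethoxyphenol under BF₃ occurs ortho to OH (BF₃-chelate control).

**Retrosynthetic overview**
1. Remove the two B-ring benzyl groups (late hydrogenolysis). This leaves the 2-aryl-3,5,7-trimethoxychromone.
2. Disconnect the C2–C1′ bond by a proposed new Pd-catalysed C2–H arylation of 3,5,7-trimethoxychromone with 1-bromo-2,5-bis(benzyloxy)-4-methoxybenzene.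
3. Open the chromone (C ring) to an α-methoxy-2-hydroxyacetophenone plus DMF-DMA, which supplies C2. Trace that ketone to 3,5-dimethoxyphenol plus methoxyacetic acid, so the A ring is present from the start.
4. Build the B-ring bromide from 2-methoxyhydroquinone by bis-benzylation and regioselective bromination.
5. Ring order: A ring (commercial), then C ring, then the B ring is attached as a preformed arene, then deprotection.

**Route**

**Step 1**
Reactants: 1 (3,5-dimethoxyphenol); 2 (methoxyacetic acid)
Product: 3, 1-(2-hydroxy-4,6-dimethoxyphenyl)-2-methoxyethan-1-one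
Conditions: BF₃·OEt₂ (neat, ~5 equiv), 80 °C, 2 h; then aq. NaOAc work-up
Reagents that add atoms: methoxyacetic acid, COCC(=O)O (compound 2)
Why: BF₃-mediated Friedel–Crafts (Hoesch-type) acylation of the electron-rich phenol goes ortho to OH through a chelated acyloxy-BF₂ species, and the product OH is H-bonded to the new C=O. No stereocenter is formed.

**Step 2**
Reactants: 3; 4 (N,N-dimethylformamide dimethyl acetal)
Product: 5, 3,5,7-trimethoxy-4H-chromen-4-one
Conditions: (i) 4 (3 equiv), toluene, 110 °C, 6 h; (ii) TFA, CH₂Cl₂, rt, 2 h (one pot after solvent swap)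
Reagents that add atoms: DMF-DMA, CN(C)C(OC)OC (supplies C2–H of the chromone)
Why: DMF-DMA condenses at the activated CH₂ to give the enaminone, and the phenol then adds in conjugate fashion and eliminates HNMe₂ (enaminone-to-chromone cyclisation). Both ArOMe groups and the new enol ether are acid-stable. No stereocenter is formed.

**Step 3**
Reactants: 6 (2-methoxybenzene-1,4-diol); 7 (benzyl bromide)
Product: 8, 1,4-bis(benzyloxy)-2-methoxybenzene
Conditions: 7 (2.4 equiv), K₂CO₃, DMF, 60 °C, N₂
Reagents that add atoms: BnBr, BrCc1ccccc1 (compound 7)
Why: Williamson bis-O-benzylation of the hydroquinone, run under N₂ to avoid quinone formation. No stereocenter is formed.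

**Step 4**
Reactants: 8; 9 (N-bromosuccinimide)
Product: 10, 1-bromo-2,5-bis(benzyloxy)-4-methoxybenzene
Conditions: 9 (1.05 equiv), MeCN, 0 °C to rt, dark
Reagents that add atoms: NBS, O=C1CCC(=O)N1Br (leaves Br)
Why: Electrophilic aromatic bromination goes at the one position that is ortho to an OBn and para to the OMe. That position is also less hindered than the site flanked by two alkoxy groups. No stereocenter is formed.

**Step 5**
Reactants: 5 (3,5,7-trimethoxychromone); 10 (aryl bromide)
Product: 11, 2-[2,5-bis(benzyloxy)-4-methoxyphenyl]-3,5,7-trimethoxy-4H-chromen-4-one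
Conditions: Pd(OAc)₂ (5 mol%), PCy₃·HBF₄ (10 mol%), PivOH (30 mol%), K₂CO₃ (2 equiv), DMA, 130 °C, 16 h
Reagents that add atoms: none beyond reactant 10 (the aryl group is delivered from 10; HBr is lost as KBr)
Why: Proposed new method: direct C2–H arylation of a 3-alkoxychromone with a hindered, electron-rich ortho-alkoxy aryl bromide. Pd(0)/PCy₃ undergoes oxidative addition into Ar–Br. Pivalate exchange gives ArPd(OPiv), and concerted metalation–deprotonation (CMD) at C2–H follows. That C–H is the β-position of a vinylogous ester, activated by the carbonyl and the ring oxygen. Reductive elimination then forms the C2–aryl bond. The 3-OMe blocks the usual C3 palladation site, the 5-OMe blocks peri C5 activation, and the A-ring C–H bonds are not acidic enough for CMD. The closest known chemistry is Pd/pivalate direct arylation of benzofurans, chromones, and enol ethers. No stereocenter is formed.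

**Step 6**
Reactants: 11
Product: 12, 5-O-methyloxyayanin-A, 2-(2,5-dihydroxy-4-methoxyphenyl)-3,5,7-trimethoxy-4H-chromen-4-one (target)
Conditions: H₂ (1 atm), 10% Pd/C, EtOAc/MeOH 1:1, rt, 3 h
Reagents that add atoms: none (H₂ only adds hydrogen; toluene is lost)
Why: Pd-catalysed hydrogenolysis of the two benzyl ethers. The aryl methyl ethers and the tetrasubstituted, electron-rich C2=C3 double bond of the flavone survive, and no Lewis acid is used that could cleave the 5-OMe. No stereocenter is formed.

**Compound list**

| No. | Name | SMILES | Role |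
|---|---|---|---|
| 1 | 3,5-Dimethoxyphenol | COc1cc(O)cc(OC)c1 | starting material |
| 2 | Methoxyacetic acid | COCC(=O)O | starting material |
| 3 | 1-(2-Hydroxy-4,6-dimethoxyphenyl)-2-methoxyethan-1-one | COCC(=O)c1c(O)cc(OC)cc1OC | intermediate |
| 4 | N,N-Dimethylformamide dimethyl acetal | CN(C)C(OC)OC | starting material |
| 5 | 3,5,7-Trimethoxy-4H-chromen-4-one | COc1cc(OC)c2c(=O)c(OC)coc2c1 | intermediate |
| 6 | 2-Methoxybenzene-1,4-diol | COc1cc(O)ccc1O | starting material |
| 7 | Benzyl bromide | BrCc1ccccc1 | starting material |
| 8 | 1,4-Bis(benzyloxy)-2-methoxybenzene | COc1cc(OCc2ccccc2)ccc1OCc1ccccc1 | intermediate |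
| 9 | N-Bromosuccinimide | O=C1CCC(=O)N1Br | starting material |
| 10 | 1-Bromo-2,5-bis(benzyloxy)-4-methoxybenzene | COc1cc(OCc2ccccc2)c(Br)cc1OCc1ccccc1 | intermediate |
| 11 | 2-[2,5-Bis(benzyloxy)-4-methoxyphenyl]-3,5,7-trimethoxychromen-4-one | COc1cc(OC)c2c(=O)c(OC)c(-c3cc(OCc4ccccc4)c(OC)cc3OCc3ccccc3)oc2c1 | intermediate |
| 12 | 5-O-Methyloxyayanin-A (achiral, no stereocenters) | COc1cc(OC)c2c(=O)c(OC)c(-c3cc(O)c(OC)cc3O)oc2c1 | target |

**Totals**
- Total steps: 6.
- Longest linear sequence: 4 steps (1→3→5→11→12, or equivalently 6→8→10→11→12).

**Three steps most likely to fail**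
1. **Step 5 (proposed new C2–H arylation).** Risks are slow oxidative addition into the hindered, very electron-rich bromide, Ar–Ar homocoupling, and competing A-ring C–H arylation.
   - Fallback (known chemistry, different approach): Claisen–Schmidt condensation of commercial 2′-hydroxy-4′,6′-dimethoxyacetophenone with 2,5-bis(benzyloxy)-4-methoxybenzaldehyde (from Rieche formylation of 8). Follow with Algar–Flynn–Oyamada cyclisation (H₂O₂/NaOH) to the 3-hydroxyflavone, then MeI/K₂CO₃ to install 3-OMe, then H₂/Pd-C.
2. **Step 1 (Friedel–Crafts acylation).** Risks are the wrong regioisomer (acylation para to OH) and partial demethylation under BF₃.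
   - Fallback: Hoesch reaction of phloroglucinol with methoxyacetonitrile (ZnCl₂/HCl, Et₂O), then Me₂SO₄/K₂CO₃ in acetone to methylate the 4,6-OH groups selectively. This leaves the chelated 2-OH and gives 3 by a different bond-forming sequence.
3. **Step 2 (enaminone formation and cyclisation on the hindered α-methoxy ketone).** The α-methoxy CH₂ is less acidic, and the 6′-OMe gives steric hindrance next to the ketone.
   - Fallback: Claisen formylation with HCO₂Et/NaH in THF to the α-formyl ketone (enol), then HCl/EtOH cyclodehydration to 5. This forms the C–C bond by a different mechanism (enolate acylation instead of enaminone condensation).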